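The constants of this chemistry are hidden from us, so we start from a ledger of partner, which needs none.

| flask | starting material | partner | temperature | remark | time |
|---|---|---|---|---|---|
| oak | 0.43 M | 1 equiv | 15 °C | run made earlier |  |
| birch | 0.29 M | 1 equiv | 26 °C | run made earlier |  |
| alder | 0.65 M | 1 equiv | 15 °C | run made earlier |  |
| Thursday's | 0.43 M (fed, over 50 min) | 1.00 equiv | 20 °C | all else is in the flask from the start; the feed brings no volume worth counting | 1.5 h |
| Tuesday's | 0.43 M (fed, over 5.0 min) | 1.00 equiv | 20 °C | all else is in the flask from the start; the feed brings no volume worth counting | 1.5 h |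
| Wednesday's | 0.43 M | 1.00 equiv (fed, over 50 min) |  | the addition at 0 °C, then warmed to 20 °C; the feed brings no volume worth counting | 1.5 h |
| Saturday's | 0.43 M | 1.00 equiv (fed, over 50 min) | 20 °C | all else is in the flask from the start; the feed brings no volume worth counting | 1.5 h |

| run | time / min | mono adduct / % | starting material / % |
|---|---|---|---|
| oak | 8.00 | 67.5 | 19.9 |
| oak | 15.0 | 75.1 | 10.5 |
| oak | 40.0 | 77.5 | 2.8 |
| oak | 90.0 | 77.3 | 1.6 |
| birch | 15.0 | 69.1 | 6.7 |
| birch | 40.0 | 68.9 | 2.9 |
| birch | 80.0 | 67.8 | 0.4 |
| birch | 120 | 68.8 | 1.4 |
| alder | 15.0 | 77.2 | 7.0 |
| alder | 40.0 | 77.6 | 2.4 |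
| alder | 80.0 | 76.3 | 1.4 |
| alder | 120 | 75.7 | 0.1 |

(standard deviation of a reading: 0.5 percentage points)



- the flask that comes out highest in amount of mono adduct, in percent of the starting material charged, or "all alike" when all lie within 1.5 percentage points (Thursday's / Tuesday's / Wednesday's / Saturday's / all alike)
- mono adduct at the end, in percent of the starting material charged, Thursday's
- mono adduct at the end, in percent of the starting material charged, Tuesday's
- mono adduct at the end, in percent of the starting material charged, Wednesday's
- mono adduct at the end, in percent of the starting material charged, Saturday's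

In the oak run after 90.0 min, the partner not held in mono adduct is 22.7% of the starting material charged. This spare partner, partner charged less mono adduct made, is our ledger. A product carrying two partners could then hold 11.3% of the starting material, but the oak readings leave 21.1% unaccounted for, which is more. So by this reading some starting material leaves without partner.

Now the settings. By hand, concentration leaves the shares alone if the competing routes share its order, and alder at 0.65 M reads 77.6% at 40.0 min against oak's 77.5% at 0.43 M. Heat may favour either route, but birch at 26 °C reads 68.8%, a larger spare of 31.2%. Feed time is next. Oak's starting material reads 2.8% at 40.0 min, and a 50 min feed is longer than that, so early in the feed the species in the flask from the start should stand in excess of the fed one. A 5.0 min feed, shorter than oak's first sample, stays near a batch. Slowly fed partner leaves starting material waiting without partner, and slowly fed starting material leaves partner waiting beside mono adduct. The cold addition at 0 °C lies below our runs, so we give it no number. We commit to Tuesday's as highest, between 68.8% and 77.3%, with Saturday's lowest.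

The forecast gives 73.6% for Thursday's, 73.4% for Tuesday's, 74.5% for Wednesday's and 41% for Saturday's, with Wednesday's highest, holding that “feeding starting material changes nothing”. We differ from it on the highest flask and on Thursday's.

The flasks give 62.3%, 76.1%, 65.6% and 24.7% in that order, with Tuesday's highest.

    starting material + partner → mono adduct + by-product (k = 0.0200 M⁻¹ s⁻¹, Ea = 45.0 kJ mol⁻¹)
    partner + mono adduct → double product + by-product (k = 9.30 × 10⁻⁴ M⁻¹ s⁻¹, Ea = 78.0 kJ mol⁻¹)
    2 starting material → homo dimer (k = 0.00210 M⁻¹ s⁻¹, Ea = 74.0 kJ mol⁻¹)
    mono adduct → over-reaction product (k = 2.20 × 10⁻⁷ s⁻¹, Ea = 106 kJ mol⁻¹)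
    partner → decomposed reagent (k = 8.90 × 10⁻⁵ s⁻¹, Ea = 83.0 kJ mol⁻¹)
    (constants at 20 °C)

Tuesday's spare partner is 23.9%, against oak's 22.7%. With 0.47% of its partner left, Tuesday's holds 76.1% mono adduct at 1.5 h and 75.2% at ten times the time, so it has nearly come to rest. Saturday's has not: its spare of 75.3% is larger than oak's, 28% of its partner is left, and over the same stretch its mono adduct goes from 24.7% to 12.3% and its double product from 17.4% to 29.7%.

Take Tuesday's flask with 1.70 equiv of partner. The ledger adds the surplus to oak's spare, giving 92.7%, while mono adduct at oak's level leaves 22.7% of the starting material for double product to hold, so we expect mono adduct to fall below oak's level. The computed flask holds 45.2% double product beside 51.1% mono adduct, with 6.6% of its partner left.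

The numbers in the tables were generated by integration with made-up constants; noise was put on by code.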